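The target is a fully substituted 4H-pyran-4-one whose C6 side chain (C1' to C11') carries its only stereocentre, an (S)-configured methyl carbinol acetate, at the penultimate carbon C10', nine methylenes from the ring. The plan rests on disconnecting the C10'–O bond to a C10'=C11' terminal alkene: a fatty acid hydratase should add water across this unactivated double bond with Markovnikov orientation and fix the configuration in a single, protecting-group-free operation. Its precursor is the achiral 3-ethyl-2-methoxy-5-methylpyranone bearing an undec-10-enyl chain at C6, built by side-chain alkylation of a triketide-derived pyranone. Acetylation of the carbinol finishes the synthesis.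

Key step: step 6

Remarks on the chemistry:
- The side chain is numbered C1' to C11' from ring carbon C6; C1' comes from the C6 methyl group of 9 and C2' to C11' from bromide 10.
- The stereocentre of the target is (S) (O > C9' > C11' > H). The structures were checked atom by atom and needed no correction.
- Compounds 3 and 7 are used as mixtures of stereoisomers and tautomers, since their stereocentres disappear on cyclisation.
- Assumption: a hydratase variant with an enlarged distal tunnel binds alkene 12 in the same register as simple 1-alkenes. The configuration of 13 is to be confirmed (Mosher ester analysis) before acetylation.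

Step 1
Reactants: 1 methyl 3-oxopentanoate; 2 iodoethane
Product: 3 methyl 2-ethyl-3-oxopentanoate (racemic)
Conditions: K2CO3, acetone, reflux
Reagents that add atoms: none
Why: β-Keto ester C-alkylation (SN2): the potassium enolate of 1 attacks the primary iodide at carbon, and the more hindered, less acidic monoethyl product resists a second alkylation.

Step 2
Reactants: 3 methyl 2-ethyl-3-oxopentanoate; 4 N-methoxy-N-methylacetamide
Product: 7 methyl 2-ethyl-4-methyl-3,5-dioxohexanoate, via dianion 5 (not isolated), via tetrahedral adduct 6 (not isolated)
Conditions: NaH, THF, 0 °C; n-BuLi, 0 °C; then 4, 0 °C → rt; 1 M HCl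
Reagents that add atoms: none
Why: Claisen-type acylation of a β-keto ester dianion: the more basic γ-terminus (C4) of 5 adds to the Weinreb amide, and the chelated tetrahedral adduct 6 holds until the acidic quench, so the acidic product is never free to quench unreacted dianion or to be acylated again.

Step 3
Reactants: 7 methyl 2-ethyl-4-methyl-3,5-dioxohexanoate
Product: 8 3-ethyl-4-hydroxy-5,6-dimethyl-2H-pyran-2-one
Conditions: DBU, toluene, 80 °C; then 1 M HCl
Reagents that add atoms: none
Why: Base-mediated lactonisation (intramolecular O-acylation) of a 3,5-diketo ester: the enolate oxygen of the C5 ketone attacks the ester, methanol is expelled, and deprotonation of the acidic 4-hydroxy-2-pyranone by DBU pulls the equilibrium to the ring-closed side.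

Step 4
Reactants: 8 3-ethyl-4-hydroxy-5,6-dimethyl-2H-pyran-2-one
Product: 9 3-ethyl-2-methoxy-5,6-dimethyl-4H-pyran-4-one
Conditions: MeOTf, CH2Cl2, 0 °C → rt; then sat. aq. NaHCO3
Reagents that add atoms: methyl trifluoromethanesulfonate, COS(=O)(=O)C(F)(F)F
Why: O-Alkylation with a hard electrophile under base-free conditions: the neutral pyranone is methylated at its most Lewis-basic oxygen, the lactone carbonyl, and loss of the C4 hydroxyl proton leaves the cross-conjugated 2-methoxy-4-pyranone, the usual outcome when methyl triflate or methyl fluorosulfonate is used on 3,5-dialkyl-4-hydroxy-2-pyranones.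

Step 5
Reactants: 9 3-ethyl-2-methoxy-5,6-dimethyl-4H-pyran-4-one; 10 10-bromodec-1-ene
Product: 12 3-ethyl-2-methoxy-5-methyl-6-(undec-10-en-1-yl)-4H-pyran-4-one, via lithium dienolate 11 (not isolated)
Conditions: LiN(SiMe3)2, THF, −78 °C; then 10, DMPU, −78 → 0 °C
Reagents that add atoms: none
Why: Vinylogous enolate alkylation (SN2): of all C–H bonds in 9 only those of the C6 methyl group are conjugated with the C4 carbonyl through C5=C6, so LiN(SiMe3)2 gives dienolate 11 selectively, and its exocyclic carbon displaces bromide from the primary halide with DMPU as activating cosolvent, the remote terminal alkene being inert.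

Step 6
Reactants: 12 3-ethyl-2-methoxy-5-methyl-6-(undec-10-en-1-yl)-4H-pyran-4-one
Product: 13 (S)-3-ethyl-6-(10-hydroxyundecyl)-2-methoxy-5-methyl-4H-pyran-4-one
Conditions: oleate hydratase (Elizabethkingia meningoseptica enzyme, tunnel-engineered variant, E. coli whole cells), FAD, hexanoic acid (decoy, chain length to be screened), citrate buffer pH 6.5, DMSO (5% v/v), 30 °C
Reagents that add atoms: water, O
Why: Proposed new method: in the FAD-containing active site, which works without net redox change, an active-site acid (a tyrosine in the Elizabethkingia enzyme) should protonate the terminal carbon C11' while a water molecule held and deprotonated by a glutamate side chain attacks the developing cationic centre C10', so that the C10'–O bond forms with Markovnikov orientation. The closest known reaction is the hydration of simple medium-chain 1-alkenes to (S)-2-alkanols by oleate hydratase in the presence of a carboxylic acid decoy, which has not been shown for an eleven-carbon chain capped by a heteroaromatic ring. No ring is closed in this step. The new stereocentre C10' is controlled by the enzyme alone, which clamps the alkene between the proton donor and the bound water so that water reaches a single face, the one that leads to (S)-2-alkanols from 1-alkenes. The step needs regioselectivity for the internal carbon, facial selectivity and chemoselectivity for the side-chain alkene, and these are secured by the greater stability of the secondary cation, by the enzyme pocket, and by C10'=C11' being the only isolated and unhindered alkene on an unbranched chain that resembles a fatty acyl tail. The open point is whether the distal hydrophobic tunnel, sized for the eight carbons that lie beyond the hydration site in oleic acid, can be opened by mutagenesis or found in a homologue so that it takes nine methylenes and the pyranone.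

Step 7
Reactants: 13 (S)-3-ethyl-6-(10-hydroxyundecyl)-2-methoxy-5-methyl-4H-pyran-4-one
Product: 14 (2S)-11-(5-ethyl-6-methoxy-3-methyl-4-oxo-4H-pyran-2-yl)undecan-2-yl acetate (target)
Conditions: Ac2O, pyridine, DMAP (cat.), CH2Cl2, 0 °C → rt
Reagents that add atoms: acetic anhydride, CC(=O)OC(C)=O
Why: DMAP-catalysed acyl transfer (esterification): the alcohol oxygen attacks the N-acetylpyridinium ion, no bond to C10' is broken and the (S) configuration is therefore retained, while the pyranone and its enol ether are inert to these conditions.

Compound list
1 | methyl 3-oxopentanoate | CCC(=O)CC(=O)OC | starting material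
2 | iodoethane | CCI | starting material
3 | methyl 2-ethyl-3-oxopentanoate (racemic) | CCC(=O)C(CC)C(=O)OC | intermediate
4 | N-methoxy-N-methylacetamide | CC(=O)N(C)OC | starting material
5 | lithium sodium 2-ethyl-1-methoxypenta-1,3-diene-1,3-diolate (dianion of 3, enolate geometry undefined, not isolated) | CC=C([O-])C(CC)=C([O-])OC.[Li+].[Na+] | intermediate
6 | lithium sodium salt of the tetrahedral adduct of 5 with 4: methyl 2-ethyl-5-hydroxy-5-[methoxy(methyl)amino]-4-methyl-3-oxohexanoate as C5 alkoxide and ester enolate (not isolated) | CC([O-])(N(C)OC)C(C)C(=O)C(CC)=C([O-])OC.[Li+].[Na+] | intermediate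
7 | methyl 2-ethyl-4-methyl-3,5-dioxohexanoate (mixture of diastereomers and tautomers) | CC(=O)C(C)C(=O)C(CC)C(=O)OC | intermediate
8 | 3-ethyl-4-hydroxy-5,6-dimethyl-2H-pyran-2-one | CCc1c(O)c(C)c(C)oc1=O | intermediate
9 | 3-ethyl-2-methoxy-5,6-dimethyl-4H-pyran-4-one | CCc1c(OC)oc(C)c(C)c1=O | intermediate
10 | 10-bromodec-1-ene | C=CCCCCCCCCBr | starting material
11 | lithium 5-ethyl-6-methoxy-3-methyl-2-methylidene-2H-pyran-4-olate (dienolate of 9, not isolated) | C=C1OC(OC)=C(CC)C([O-])=C1C.[Li+] | intermediate
12 | 3-ethyl-2-methoxy-5-methyl-6-(undec-10-en-1-yl)-4H-pyran-4-one | CCc1c(OC)oc(CCCCCCCCCC=C)c(C)c1=O | intermediate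
13 | (S)-3-ethyl-6-(10-hydroxyundecyl)-2-methoxy-5-methyl-4H-pyran-4-one | CCc1c(OC)oc(CCCCCCCCC[C@H](C)O)c(C)c1=O | intermediate
14 | (2S)-11-(5-ethyl-6-methoxy-3-methyl-4-oxo-4H-pyran-2-yl)undecan-2-yl acetate | CCc1c(OC)oc(CCCCCCCCC[C@H](C)OC(C)=O)c(C)c1=O | target

Total step count: 7
Longest linear sequence: 7 steps (1 → 3 → 7 → 8 → 9 → 12 → 13 → 14)

Steps most likely to fail

Step 6 (Proposed new method). What may go wrong: the long chain with its pyranone cap may fail to enter the distal tunnel, so that no turnover takes place, or the alkene may bind in a shifted register so that water is delivered with poor facial selectivity. The fallback uses known chemistry, sets out from 12 and comes back to the route at 13. Tsuji–Wacker oxidation of the terminal alkene of 12 (PdCl2 cat., CuCl, O2, DMF/H2O, rt) should give the methyl ketone 3-ethyl-2-methoxy-5-methyl-6-(10-oxoundecyl)-4H-pyran-4-one F1. Reduction of this ketone with a Prelog-selective alcohol dehydrogenase (NADH recycled with propan-2-ol, phosphate buffer pH 7, 30 °C) should then give 13. This enzyme class reduces long-chain 2-alkanones to (S)-2-alkanols, and the vinylogous ester carbonyl of the ring is not a substrate.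

Step 5. What may go wrong: slow SN2 attack of the dienolate on the unactivated bromide, during which the anion decomposes on warming or the product is deprotonated at C1' and alkylated a second time. The fallback moves the chain into the pyranone construction, sets out from 3 and comes back at 12. Commercial dodec-11-enoic acid (C=CCCCCCCCCCC(=O)O) would be coupled with N,O-dimethylhydroxylamine hydrochloride (EDC hydrochloride, N-methylmorpholine, CH2Cl2) to N-methoxy-N-methyldodec-11-enamide F2. Dianion 5, generated from 3 as in step 2, would add to this amide and give, through the lithium sodium tetrahedral adduct F3 (not isolated) and acidic quench, methyl 2-ethyl-4-methyl-3,5-dioxohexadec-15-enoate F4. DBU in toluene would close this to 3-ethyl-4-hydroxy-5-methyl-6-(undec-10-en-1-yl)-2H-pyran-2-one F5, and methyl triflate in CH2Cl2, as in step 4, would convert it into 12.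

Step 4. What may go wrong: methylation at the C4 hydroxyl oxygen in place of the lactone carbonyl oxygen, which would lead to the regioisomeric 4-methoxy-2-pyranone and erode the supply of 9. The fallback avoids the O-methylation altogether, sets out from 7 and comes back at 9. Diketo ester 7 would be cyclodehydrated directly with PPh3 and CCl4 in THF at rt. The enol of the C5 ketone is activated as an oxyphosphonium salt and the ester carbonyl oxygen closes the ring with loss of triphenylphosphine oxide. The ester methoxy group thus becomes the C2 methoxy group of 9 and no regiochemical choice arises. This fallback makes no new compound (F0).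

Further compounds
F1 | step 6 | 3-ethyl-2-methoxy-5-methyl-6-(10-oxoundecyl)-4H-pyran-4-one | CCc1c(OC)oc(CCCCCCCCCC(C)=O)c(C)c1=O
F2 | step 5 | N-methoxy-N-methyldodec-11-enamide | C=CCCCCCCCCCC(=O)N(C)OC
F3 | step 5 | lithium sodium tetrahedral adduct of 5 with F2 (not isolated) | C=CCCCCCCCCCC([O-])(N(C)OC)C(C)C(=O)C(CC)=C([O-])OC.[Li+].[Na+]
F4 | step 5 | methyl 2-ethyl-4-methyl-3,5-dioxohexadec-15-enoate | C=CCCCCCCCCCC(=O)C(C)C(=O)C(CC)C(=O)OC
F5 | step 5 | 3-ethyl-4-hydroxy-5-methyl-6-(undec-10-en-1-yl)-2H-pyran-2-one | CCc1c(O)c(C)c(CCCCCCCCCC=C)oc1=O
F0 | step 4 | none | none
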